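**Retrosynthetic overview**
1. Target ← O-methylation of the C5 tertiary o-quinol ← allylboration of the C5 carbonyl of a 2,3-dihydrobenzofuran-5,6-dione ← oxidative demethylation of the 6-hydroxy-5-methoxy arene; ring A is dearomatised last.
2. C3 methyl ← C3 methyl ester (reduction, tosylation, hydride displacement), after cis-to-trans epimerisation at C3.
3. Feature used: C2 (benzofuran numbering) is a benzylic ether carbon, flanked by O1 and the trimethoxyphenyl ring C and bonded to C3, which sits on C3a of ring A. A carbene at C3 on the aromatic precursor of ring A can therefore insert into the C2–H bond of a 3,4,5-trimethoxybenzyl aryl ether, forming C2–C3 and closing ring B (O1, C2, C3, C3a, C7a).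
4. Diazo ester ← aryl acetate (diazo transfer) ← phenol + 3,4,5-trimethoxybenzyl chloride; phenol ← homovanillic acid (esterification, MOM protection, bromination, borylation/oxidation).
5. Ring order: rings A and C come from the starting materials; ring B is the only ring formed (step 7).

Key step: step 7

Assumption: the S-configured phthalimido-tert-leucinate catalyst is taken to give the (2R,3S) cis esters in this reaction class, so Rh2(R-PTTL)4 is used to reach 2S; if the sense is opposite on this substrate, the antipodal catalyst is used and nothing else changes.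

**Step 1**
Reactants: 1 homovanillic acid
Product: 2 methyl 2-(4-hydroxy-3-methoxyphenyl)acetate
Conditions: MeOH, H2SO4 (cat.), reflux
Reagents that add atoms: methanol, CO
Why: Fischer esterification of the aliphatic acid, which leaves the phenol untouched.

**Step 2**
Reactants: 2 methyl 2-(4-hydroxy-3-methoxyphenyl)acetate
Product: 3 methyl 2-[3-methoxy-4-(methoxymethoxy)phenyl]acetate
Conditions: MOMCl, iPr2NEt, CH2Cl2, 0 °C → rt
Reagents that add atoms: chloromethyl methyl ether, COCCl
Why: O-alkylation of the phenol to a MOM acetal, which survives the base, hydride, palladium and carbene steps and is removed by acid in step 12.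

**Step 3**
Reactants: 3 methyl 2-[3-methoxy-4-(methoxymethoxy)phenyl]acetate
Product: 4 methyl 2-[2-bromo-5-methoxy-4-(methoxymethoxy)phenyl]acetate
Conditions: NBS, MeCN, 0 °C → rt
Reagents that add atoms: N-bromosuccinimide, O=C1CCC(=O)N1Br
Why: electrophilic aromatic bromination goes to the unhindered position para to the methoxy group and ortho to the CH2 side chain, as is usual for 3,4-dialkoxyphenylacetates.

**Step 4**
Reactants: 4 methyl 2-[2-bromo-5-methoxy-4-(methoxymethoxy)phenyl]acetate
Product: 6 methyl 2-[2-hydroxy-5-methoxy-4-(methoxymethoxy)phenyl]acetate, via aryl pinacol boronate 5 (not isolated)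
Conditions: B2pin2, Pd(dppf)Cl2 (3 mol %), KOAc, 1,4-dioxane, 85 °C; then NaBO3·4H2O, THF/H2O, rt
Reagents that add atoms: bis(pinacolato)diboron, CC1(C)OB(OC1(C)C)B1OC(C)(C)C(C)(C)O1 (boron group of 5); NaBO3·4H2O, [Na+].[Na+].O[B-]1(O)OO[B-](O)(O)OO1 (hydroxyl oxygen of 6)
Why: Miyaura borylation (oxidative addition of the aryl bromide to zerovalent palladium, transmetalation with the acetate-activated diboron) followed by perborate oxidation of the C–B bond with aryl migration to oxygen; both stages are mild enough for the methyl ester and the MOM ether.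

**Step 5**
Reactants: 6 methyl 2-[2-hydroxy-5-methoxy-4-(methoxymethoxy)phenyl]acetate; 7 3,4,5-trimethoxybenzyl chloride
Product: 8 methyl 2-[5-methoxy-4-(methoxymethoxy)-2-(3,4,5-trimethoxybenzyloxy)phenyl]acetate
Conditions: K2CO3, DMF, 50 °C, argon
Reagents that add atoms: none
Why: Williamson etherification by SN2 attack of the phenoxide on the benzylic chloride; K2CO3 is too weak to enolise the ester, and argon keeps the electron-rich phenoxide from air oxidation.

**Step 6**
Reactants: 8 methyl 2-[5-methoxy-4-(methoxymethoxy)-2-(3,4,5-trimethoxybenzyloxy)phenyl]acetate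
Product: 9 methyl 2-diazo-2-[5-methoxy-4-(methoxymethoxy)-2-(3,4,5-trimethoxybenzyloxy)phenyl]acetate
Conditions: p-ABSA, DBU, MeCN, 0 °C → rt
Reagents that add atoms: 4-acetamidobenzenesulfonyl azide, CC(=O)Nc1ccc(cc1)S(=O)(=O)N=[N+]=[N-]
Why: Regitz diazo transfer from the sulfonyl azide to the DBU-generated benzylic ester enolate, the standard route to aryldiazoacetates.

**Step 7**
Reactants: 9 methyl 2-diazo-2-[5-methoxy-4-(methoxymethoxy)-2-(3,4,5-trimethoxybenzyloxy)phenyl]acetate
Product: 10 methyl (2S,3R)-5-methoxy-6-(methoxymethoxy)-2-(3,4,5-trimethoxyphenyl)-2,3-dihydrobenzofuran-3-carboxylate (cis)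
Conditions: Rh2(R-PTTL)4 (1 mol %), toluene, −78 °C, slow addition of 9
Reagents that add atoms: none
Why: The dirhodium catalyst takes up the diazo carbon of 9, N2 leaves, and the electrophilic donor/acceptor rhodium carbene at the future C3 reaches the benzylic ether C–H bond of the future C2 five atoms away; C–C bond formation and hydride transfer occur in one asynchronous three-centre step that releases the catalyst. The closest known reaction type is the dirhodium-carboxylate-catalysed enantioselective intramolecular C–H insertion of 2-(benzyloxy)aryl diazoacetates, which gives cis-2-aryl-2,3-dihydrobenzofuran-3-carboxylates. Ring B (O1, C2, C3, C3a, C7a) closes by this 1,5-insertion, with C2–C3 as its only new bond. C2 is set by the chiral pocket of the four phthalimido-tert-leucinate ligands, which lets only one of the two enantiotopic benzylic hydrogens reach the carbene, and C3 is set relative to C2 in the same transition state, with the aryl group and the ester cis under kinetic control. The step needs site selectivity for this C–H bond over addition to ring C, insertion at the MOM methylene and carbene dimerisation; the bond is activated by both the ether oxygen and the electron-rich arene, it is the only one within five-membered-ring reach, and slow addition at low temperature keeps the diazo concentration low.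

**Step 8**
Reactants: 10 methyl (2S,3R)-5-methoxy-6-(methoxymethoxy)-2-(3,4,5-trimethoxyphenyl)-2,3-dihydrobenzofuran-3-carboxylate
Product: 11 methyl (2S,3S)-5-methoxy-6-(methoxymethoxy)-2-(3,4,5-trimethoxyphenyl)-2,3-dihydrobenzofuran-3-carboxylate (trans)
Conditions: NaOMe (0.3 equiv), MeOH, rt
Reagents that add atoms: none
Why: reversible enolisation of the C3 ester equilibrates the hindered cis isomer to the more stable trans isomer; C2 should be untouched because elimination of the aryloxide from the ring enolate has poor orbital overlap in the five-membered ring.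

**Step 9**
Reactants: 11 methyl (2S,3S)-5-methoxy-6-(methoxymethoxy)-2-(3,4,5-trimethoxyphenyl)-2,3-dihydrobenzofuran-3-carboxylate
Product: 12 [(2S,3R)-5-methoxy-6-(methoxymethoxy)-2-(3,4,5-trimethoxyphenyl)-2,3-dihydrobenzofuran-3-yl]methanol
Conditions: LiAlH4, THF, 0 °C; then H2O, aq. NaOH
Reagents that add atoms: none
Why: hydride reduction of the ester to the primary alcohol without touching either stereocentre (the C3 descriptor changes by priority only).

**Step 10**
Reactants: 12 [(2S,3R)-5-methoxy-6-(methoxymethoxy)-2-(3,4,5-trimethoxyphenyl)-2,3-dihydrobenzofuran-3-yl]methanol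
Product: 13 [(2S,3R)-5-methoxy-6-(methoxymethoxy)-2-(3,4,5-trimethoxyphenyl)-2,3-dihydrobenzofuran-3-yl]methyl 4-methylbenzenesulfonate
Conditions: TsCl, Et3N, DMAP (cat.), CH2Cl2, 0 °C → rt
Reagents that add atoms: p-toluenesulfonyl chloride, Cc1ccc(cc1)S(Cl)(=O)=O
Why: sulfonylation of the unhindered primary alcohol gives a leaving group for hydride displacement.

**Step 11**
Reactants: 13 [(2S,3R)-5-methoxy-6-(methoxymethoxy)-2-(3,4,5-trimethoxyphenyl)-2,3-dihydrobenzofuran-3-yl]methyl 4-methylbenzenesulfonate
Product: 14 (2S,3S)-5-methoxy-6-(methoxymethoxy)-3-methyl-2-(3,4,5-trimethoxyphenyl)-2,3-dihydrobenzofuran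
Conditions: LiBHEt3, THF, 0 °C → rt
Reagents that add atoms: none
Why: SN2 displacement of the primary tosylate by hydride turns CH2OTs into the C3 methyl group without breaking a bond at C3.

**Step 12**
Reactants: 14 (2S,3S)-5-methoxy-6-(methoxymethoxy)-3-methyl-2-(3,4,5-trimethoxyphenyl)-2,3-dihydrobenzofuran
Product: 15 (2S,3S)-5-methoxy-3-methyl-2-(3,4,5-trimethoxyphenyl)-2,3-dihydrobenzofuran-6-ol
Conditions: HCl (cat.), MeOH, 40 °C
Reagents that add atoms: none
Why: acid-catalysed transacetalisation removes the MOM group as dimethoxymethane under conditions too mild to ionise the C2–O1 bond of the already trans ring.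

**Step 13**
Reactants: 15 (2S,3S)-5-methoxy-3-methyl-2-(3,4,5-trimethoxyphenyl)-2,3-dihydrobenzofuran-6-ol
Product: 16 (2S,3S)-3-methyl-2-(3,4,5-trimethoxyphenyl)-2,3-dihydrobenzofuran-5,6-dione
Conditions: PhI(OAc)2 (1.05 equiv), MeCN/H2O 4:1, 0 °C; cold extractive work-up, used at once
Reagents that add atoms: water, O
Why: hypervalent iodine oxidative demethylation of a 2-methoxyphenol, in which the iodine-activated phenol is attacked by water at C5 (the carbon whose positive charge the methoxy group stabilises) and methanol is lost; O1 makes the C6 carbonyl a vinylogous ester, which stabilises the quinone.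

**Step 14**
Reactants: 16 (2S,3S)-3-methyl-2-(3,4,5-trimethoxyphenyl)-2,3-dihydrobenzofuran-5,6-dione
Product: 18 (2S,3S,5R)-5-allyl-5-hydroxy-3-methyl-2-(3,4,5-trimethoxyphenyl)-2,3-dihydrobenzofuran-6(5H)-one, via diisopinocampheylborinate ester 17 (not isolated)
Conditions: B-allyldiisopinocampheylborane (1.3 equiv, of the enantiomeric series that gives the 5R alcohol), Et2O/pentane, −78 °C; then MeOH, pH 7 phosphate buffer, rt
Reagents that add atoms: B-allyldiisopinocampheylborane, C=CCB(C1CC2CC(C1C)C2(C)C)C1CC2CC(C1C)C2(C)C
Why: Proposed new method: allylboration of carbonyl groups by this reagent through a closed six-membered chair transition state is known, and o-quinones are known to take allyl-metal reagents by 1,2-addition, but a reagent-controlled, face-selective allylboration of an o-quinone carbonyl has not been shown; C5 should react because the C6 carbonyl is deactivated as a vinylogous ester (O1–C7a=C7–C6=O), boron should bind the C5 oxygen on the side of C4–H and away from the C6 oxygen so that the C6 flank takes the equatorial place of the large group, and the reagent enantiomer is chosen to deliver allyl to the face anti to the C3 methyl group, which is 5R; the closest known reaction type is the asymmetric allylboration of aldehydes and ketones with B-allyldiisopinocampheylborane.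

**Step 15**
Reactants: 18 (2S,3S,5R)-5-allyl-5-hydroxy-3-methyl-2-(3,4,5-trimethoxyphenyl)-2,3-dihydrobenzofuran-6(5H)-one
Product: 19 (2S,3S,5R)-5-allyl-5-methoxy-3-methyl-2-(3,4,5-trimethoxyphenyl)-2,3-dihydrobenzofuran-6(5H)-one
Conditions: MeI (excess), Ag2O, MeCN, 35 °C, dark
Reagents that add atoms: iodomethane, CI
Why: Purdie methylation of the tertiary α-ketol oxygen under neutral conditions, which avoids a free alkoxide (no α-ketol shift or anionic oxy-Cope rearrangement) and breaks no bond at C5.

**Compound list**
1 | homovanillic acid | COc1cc(CC(=O)O)ccc1O | starting material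
2 | methyl 2-(4-hydroxy-3-methoxyphenyl)acetate | COC(=O)Cc1ccc(O)c(OC)c1 | intermediate
3 | methyl 2-[3-methoxy-4-(methoxymethoxy)phenyl]acetate | COCOc1ccc(CC(=O)OC)cc1OC | intermediate
4 | methyl 2-[2-bromo-5-methoxy-4-(methoxymethoxy)phenyl]acetate | COC(=O)Cc1cc(OC)c(OCOC)cc1Br | intermediate
5 | methyl 2-[5-methoxy-4-(methoxymethoxy)-2-(4,4,5,5-tetramethyl-1,3,2-dioxaborolan-2-yl)phenyl]acetate | COC(=O)Cc1cc(OC)c(OCOC)cc1B1OC(C)(C)C(C)(C)O1 | intermediate
6 | methyl 2-[2-hydroxy-5-methoxy-4-(methoxymethoxy)phenyl]acetate | COC(=O)Cc1cc(OC)c(OCOC)cc1O | intermediate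
7 | 3,4,5-trimethoxybenzyl chloride | COc1cc(CCl)cc(OC)c1OC | starting material
8 | methyl 2-[5-methoxy-4-(methoxymethoxy)-2-(3,4,5-trimethoxybenzyloxy)phenyl]acetate | COC(=O)Cc1cc(OC)c(OCOC)cc1OCc1cc(OC)c(OC)c(OC)c1 | intermediate
9 | methyl 2-diazo-2-[5-methoxy-4-(methoxymethoxy)-2-(3,4,5-trimethoxybenzyloxy)phenyl]acetate | COC(=O)C(=[N+]=[N-])c1cc(OC)c(OCOC)cc1OCc1cc(OC)c(OC)c(OC)c1 | intermediate
10 | methyl (2S,3R)-5-methoxy-6-(methoxymethoxy)-2-(3,4,5-trimethoxyphenyl)-2,3-dihydrobenzofuran-3-carboxylate (cis) | COc1cc2c(cc1OCOC)O[C@H](c1cc(OC)c(OC)c(OC)c1)[C@@H]2C(=O)OC | intermediate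
11 | methyl (2S,3S)-5-methoxy-6-(methoxymethoxy)-2-(3,4,5-trimethoxyphenyl)-2,3-dihydrobenzofuran-3-carboxylate (trans) | COc1cc2c(cc1OCOC)O[C@H](c1cc(OC)c(OC)c(OC)c1)[C@H]2C(=O)OC | intermediate
12 | [(2S,3R)-5-methoxy-6-(methoxymethoxy)-2-(3,4,5-trimethoxyphenyl)-2,3-dihydrobenzofuran-3-yl]methanol | COc1cc2c(cc1OCOC)O[C@H](c1cc(OC)c(OC)c(OC)c1)[C@H]2CO | intermediate
13 | [(2S,3R)-5-methoxy-6-(methoxymethoxy)-2-(3,4,5-trimethoxyphenyl)-2,3-dihydrobenzofuran-3-yl]methyl 4-methylbenzenesulfonate | COc1cc2c(cc1OCOC)O[C@H](c1cc(OC)c(OC)c(OC)c1)[C@H]2COS(=O)(=O)c1ccc(C)cc1 | intermediate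
14 | (2S,3S)-5-methoxy-6-(methoxymethoxy)-3-methyl-2-(3,4,5-trimethoxyphenyl)-2,3-dihydrobenzofuran | COc1cc2c(cc1OCOC)O[C@H](c1cc(OC)c(OC)c(OC)c1)[C@H]2C | intermediate
15 | (2S,3S)-5-methoxy-3-methyl-2-(3,4,5-trimethoxyphenyl)-2,3-dihydrobenzofuran-6-ol | COc1cc2c(cc1O)O[C@H](c1cc(OC)c(OC)c(OC)c1)[C@H]2C | intermediate
16 | (2S,3S)-3-methyl-2-(3,4,5-trimethoxyphenyl)-2,3-dihydrobenzofuran-5,6-dione | O=C1C=C2C(=CC1=O)O[C@H](c1cc(OC)c(OC)c(OC)c1)[C@H]2C | intermediate
17 | (2S,3S,5R)-5-allyl-5-[bis(2,6,6-trimethylbicyclo[3.1.1]heptan-3-yl)boranyloxy]-3-methyl-2-(3,4,5-trimethoxyphenyl)-2,3-dihydrobenzofuran-6(5H)-one (isopinocampheyl groups drawn without their configuration, here and in step 14) | C=CC[C@@]1(OB(C3CC4CC(C3C)C4(C)C)C3CC4CC(C3C)C4(C)C)C=C2C(=CC1=O)O[C@H](c1cc(OC)c(OC)c(OC)c1)[C@H]2C | intermediate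
18 | (2S,3S,5R)-5-allyl-5-hydroxy-3-methyl-2-(3,4,5-trimethoxyphenyl)-2,3-dihydrobenzofuran-6(5H)-one | C=CC[C@@]1(O)C=C2C(=CC1=O)O[C@H](c1cc(OC)c(OC)c(OC)c1)[C@H]2C | intermediate
19 | (2S,3S,5R)-5-allyl-5-methoxy-3-methyl-2-(3,4,5-trimethoxyphenyl)-2,3-dihydrobenzofuran-6(5H)-one | C=CC[C@@]1(OC)C=C2C(=CC1=O)O[C@H](c1cc(OC)c(OC)c(OC)c1)[C@H]2C | target

**Total step count:** 15
**Longest linear sequence:** 15 steps (1 → 19)

**Steps most likely to fail**

Step 14 (labelled). The two flanks of the C5 carbonyl are both flat sp2 carbons, so the reagent may discriminate the faces poorly. The borane may also reduce the quinone by electron transfer or add to the C6 carbonyl. The fallback uses known chemistry, sets out from phenol 15 and comes back at target 19, so that steps 13 to 15 are not needed. It is the oxidative nucleophilic substitution of a 2-alkoxyarenol with a hypervalent iodine reagent and an allylsilane: PhI(OCOCF3)2 and allyltrimethylsilane in CH2Cl2 at −78 °C. The oxidised phenol is attacked at C5, the carbon that carries the methoxy group, so allyl and methoxy end on the same carbon and no methylation is required. No control over C5 is expected, and 19 would be separated by chromatography from its C5 epimer, (2S,3S,5S)-5-allyl-5-methoxy-3-methyl-2-(3,4,5-trimethoxyphenyl)-2,3-dihydrobenzofuran-6(5H)-one F1.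

Step 13. Water may attack the oxidised phenol at C3a instead of C5. The free quinone may also enolise through C3–H (vinylogous to the C5 carbonyl) to a quinone methide and then aromatise to a benzofuran catechol, which would erase C2 and C3. The fallback sets out from 15 and comes back at 16. Oxidation with PhI(OAc)2 in MeOH at 0 °C, the standard formation of an o-quinone monoketal from a 2-methoxyphenol, should give (2S,3S)-5,5-dimethoxy-3-methyl-2-(3,4,5-trimethoxyphenyl)-2,3-dihydrobenzofuran-6(5H)-one F2, which can be purified and stored. The ketal is hydrolysed with dilute aqueous CF3CO2H in CH2Cl2 at 0 °C directly before step 14, so the free quinone 16 exists only briefly.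

Step 7. Enantioselectivity may be eroded because the very electron-rich carbene aryl group and benzyl ether make the transition state early; carbene dimerisation may also compete. The fallback replaces catalyst control by classical resolution; it sets out from 10 of whatever enantiomeric purity and comes back at 12. KOH in MeOH/H2O at reflux epimerises C3 and saponifies in one operation to (2S,3S)-5-methoxy-6-(methoxymethoxy)-2-(3,4,5-trimethoxyphenyl)-2,3-dihydrobenzofuran-3-carboxylic acid F3 (acidified cold to about pH 4 to keep the MOM group). The acid is crystallised to constant rotation as its 1-phenylethylammonium salt F4, where the amine enantiomer is chosen to give the less soluble salt with the (2S,3S) acid, and released again with cold aqueous citric acid. Reduction of the acid with LiAlH4 in THF then gives alcohol 12 directly, so steps 8 and 9 are not needed.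

**Further compounds**
F1 | step 14 | (2S,3S,5S)-5-allyl-5-methoxy-3-methyl-2-(3,4,5-trimethoxyphenyl)-2,3-dihydrobenzofuran-6(5H)-one | C=CC[C@]1(OC)C=C2C(=CC1=O)O[C@H](c1cc(OC)c(OC)c(OC)c1)[C@H]2C
F2 | step 13 | (2S,3S)-5,5-dimethoxy-3-methyl-2-(3,4,5-trimethoxyphenyl)-2,3-dihydrobenzofuran-6(5H)-one | COC1(OC)C=C2C(=CC1=O)O[C@H](c1cc(OC)c(OC)c(OC)c1)[C@H]2C
F3 | step 7 | (2S,3S)-5-methoxy-6-(methoxymethoxy)-2-(3,4,5-trimethoxyphenyl)-2,3-dihydrobenzofuran-3-carboxylic acid | COc1cc2c(cc1OCOC)O[C@H](c1cc(OC)c(OC)c(OC)c1)[C@H]2C(=O)O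
F4 | step 7 | 1-phenylethylammonium (2S,3S)-5-methoxy-6-(methoxymethoxy)-2-(3,4,5-trimethoxyphenyl)-2,3-dihydrobenzofuran-3-carboxylate (cation drawn without its configuration) | COc1cc2c(cc1OCOC)O[C@H](c1cc(OC)c(OC)c(OC)c1)[C@H]2C(=O)[O-].CC([NH3+])c1ccccc1
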